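The seven-membered ring of the hexahydroazulene is opened at two bonds, C3a–C4 and C6=C7, which separates a cyclopentene-based four-carbon unit (C7, C8, C8a, C3a) from a three-carbon unit (C4–C6 plus the carboxyl carbon on C6). The key step exploits that C3a is the inner carbon of the tetrasubstituted C3=C3a alkene (an enol triflate carbon) while C6 bears an ester-level carbon (a phosphonoacetate carbon): in one flask a B-alkyl Suzuki–Miyaura coupling forms C3a–C4 and a ring-closing Horner–Wadsworth–Emmons olefination forms C6=C7. Its precursor is an enol triflate carrying a CH2CHO arm on the quaternary carbon. The quaternary centre C8a is set earlier by an enantioselective decarboxylative allylation.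

Key step: step 8

Assumption: the (R)-configured PHOX ligand is taken to give the (R)-ketone in step 2, the mirror image of the established (S)-ligand to (S)-2-allyl-2-alkylcycloalkanone correlation.

Step 1
Reactants: 1 diallyl adipate (diprop-2-en-1-yl hexanedioate)
Product: 3 prop-2-en-1-yl 1-methyl-2-oxocyclopentane-1-carboxylate (racemic), via sodium ketoester enolate 2 (not isolated)
Conditions: NaH (1.05 equiv), THF, 40 °C; then MeI, 25 → 45 °C
Reagents that add atoms: iodomethane, CI
Why: Dieckmann condensation of the symmetrical diester should give the stabilised β-keto ester enolate, which is C-methylated in the same flask; the quaternary centre is racemic here and is reset in step 2.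

Step 2
Reactants: 3 prop-2-en-1-yl 1-methyl-2-oxocyclopentane-1-carboxylate
Product: 4 (2R)-2-methyl-2-(prop-2-en-1-yl)cyclopentan-1-one
Conditions: Pd2(dba)3 (2.5 mol %), (R)-t-BuPHOX [(4R)-4-tert-butyl-2-[2-(diphenylphosphanyl)phenyl]-4,5-dihydro-1,3-oxazole] (6 mol %), toluene, 25 °C
Reagents that add atoms: none
Why: In this decarboxylative asymmetric allylic alkylation (Tsuji allylation with a chiral PHOX ligand), loss of CO2 gives a prochiral palladium enolate and π-allyl fragment that recombine under ligand control, so both enantiomers of 3 should converge on the (R)-quaternary centre.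

Step 3
Reactants: 4 (2R)-2-methyl-2-(prop-2-en-1-yl)cyclopentan-1-one
Product: 6 (2R)-5-(2-hydroxypropan-2-yl)-2-methyl-2-(prop-2-en-1-yl)cyclopentan-1-one (mixture of C5 epimers), via lithium enolate 5 (not isolated)
Conditions: LiN(i-Pr)2 (1.1 equiv), THF, −78 °C; acetone, −78 °C; aq. NH4Cl at −78 °C
Reagents that add atoms: acetone, CC(C)=O
Why: C5 is the only enolisable position, so the directed aldol addition to acetone must occur there, and the new C5 stereocentre is irrelevant because it becomes sp2 in step 4.

Step 4
Reactants: 6 (2R)-5-(2-hydroxypropan-2-yl)-2-methyl-2-(prop-2-en-1-yl)cyclopentan-1-one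
Product: 7 (2R)-2-methyl-5-(propan-2-ylidene)-2-(prop-2-en-1-yl)cyclopentan-1-one
Conditions: p-TsOH·H2O (cat.), benzene, reflux, Dean–Stark trap
Reagents that add atoms: none
Why: Acid-catalysed dehydration of the tertiary aldol (second stage of an aldol condensation) should give the conjugated exocyclic enone as the thermodynamic isomer, with the non-enolisable quaternary centre untouched.

Step 5
Reactants: 7 (2R)-2-methyl-5-(propan-2-ylidene)-2-(prop-2-en-1-yl)cyclopentan-1-one
Product: 9 (5R)-5-methyl-2-(propan-2-yl)-5-(prop-2-en-1-yl)cyclopent-1-en-1-yl trifluoromethanesulfonate, via lithium enolate 8 (not isolated)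
Conditions: Li (2.2 equiv), NH3(l)/THF, t-BuOH (1.0 equiv), −78 °C; NH3 removed; PhNTf2 (1.3 equiv), THF, 0 → 25 °C; aqueous work-up
Reagents that add atoms: N-phenylbis(trifluoromethanesulfonimide), O=S(=O)(N(c1ccccc1)S(=O)(=O)C(F)(F)F)C(F)(F)F
Why: Dissolving-metal conjugate reduction of the enone delivers the only possible enolate (the other α-carbon is quaternary), which is O-sulfonylated to the tetrasubstituted enol triflate while the isolated terminal alkene is not reduced.

Step 6
Reactants: 9 (5R)-5-methyl-2-(propan-2-yl)-5-(prop-2-en-1-yl)cyclopent-1-en-1-yl trifluoromethanesulfonate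
Product: 10 (5R)-5-methyl-5-(2-oxoethyl)-2-(propan-2-yl)cyclopent-1-en-1-yl trifluoromethanesulfonate
Conditions: OsO4 (2 mol %), NaIO4 (4 equiv), 2,6-lutidine, 1,4-dioxane/H2O, 25 °C
Reagents that add atoms: osmium tetroxide, O=[Os](=O)(=O)=O (oxygen donor, turned over by sodium periodate, [Na+].[O-]I(=O)(=O)=O)
Why: In this Lemieux–Johnson cleavage the unhindered monosubstituted alkene should be dihydroxylated far faster than the electron-poor, tetrasubstituted enol triflate, and periodate cleaves the diol to the aldehyde.

Step 7
Reactants: 11 diethyl prop-2-en-1-ylphosphonate (diethyl allylphosphonate)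
Product: 14 ethyl 2-(diethoxyphosphoryl)but-3-enoate (racemic), via lithiated allylphosphonate 12 (not isolated), via lithium phosphonoacetate salt 13 (not isolated)
Conditions: LiN(i-Pr)2 (2.1 equiv), THF, −78 °C; ClCO2Et (1.0 equiv), −78 °C; AcOH, −78 °C; cold neutral work-up, used at once
Reagents that add atoms: ethyl chloroformate, CCOC(=O)Cl
Why: The lithiated allylphosphonate is C-acylated next to phosphorus, the product is held as its doubly stabilised anion by the second equivalent of base, and kinetic protonation at the carbon between the two acceptors should return the vinyl (β,γ-unsaturated) phosphonoacetate (acylation of a phosphonate carbanion).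

Step 8
Reactants: 14 ethyl 2-(diethoxyphosphoryl)but-3-enoate; 10 (5R)-5-methyl-5-(2-oxoethyl)-2-(propan-2-yl)cyclopent-1-en-1-yl trifluoromethanesulfonate
Product: 17 ethyl (8aR)-8a-methyl-3-(propan-2-yl)-1,2,4,5,8,8a-hexahydroazulene-6-carboxylate, via alkylborane 15 (not isolated), via coupled phosphonate aldehyde 16 (not isolated)
Conditions: 14 (1.3 equiv), 9-BBN-H (1.2 equiv), THF, 0 → 25 °C; then 10 (1.0 equiv), PdCl2(dppf) (10 mol %), AsPh3 (10 mol %), Cs2CO3 (3.5 equiv), DMF/THF/H2O, 0.02 M, 25 → 60 °C
Reagents that add atoms: none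
Why: 9-BBN-H adds anti-Markovnikov to the vinyl group of 14, and the primary alkylborane 15, activated by the aqueous carbonate, transmetalates to the alkenylpalladium species formed by oxidative addition into the C–OTf bond of 10, so that reductive elimination forms the C3a–C4 bond of 16 (B-alkyl Suzuki–Miyaura coupling). The same base then deprotonates the phosphonoacetate carbon of 16, which adds to the aldehyde and expels diethyl phosphate through the oxaphosphetane, forming the C6=C7 bond (intramolecular Horner–Wadsworth–Emmons olefination). The closest known reaction types are sp2–sp3 Suzuki couplings of hindered cycloalkenyl triflates and phosphonate ring closures to cycloalkene carboxylates, combined here in one flask as a formal (4+3) annulation. The seven-membered ring closes in the olefination event, by 7-exo-trig attack of the carbanion on the carbonyl followed by syn-elimination, and the ring itself allows only the alkene geometry with C5 and C8 cis. No stereocentre is formed; the quaternary C8a is a non-epimerisable spectator. The step needs coupling at the triflate without loss of the free aldehyde, secured by the inertness of B-alkyl-9-BBN reagents to aldehydes and by leaving no excess 9-BBN-H, and it needs cyclisation instead of oligomerisation, favoured by dilution and by the fact that an intermolecular olefination of the usual E sense would still converge on 17 through intramolecular coupling.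

Step 9
Reactants: 17 ethyl (8aR)-8a-methyl-3-(propan-2-yl)-1,2,4,5,8,8a-hexahydroazulene-6-carboxylate
Product: 18 [(8aR)-8a-methyl-3-(propan-2-yl)-1,2,4,5,8,8a-hexahydroazulen-6-yl]methanol
Conditions: i-Bu2AlH (2.5 equiv), CH2Cl2, −78 → 0 °C; aq. Rochelle salt
Reagents that add atoms: none
Why: i-Bu2AlH should reduce the conjugated ester by 1,2-hydride delivery to the primary allylic alcohol without touching the unactivated tri- and tetrasubstituted alkenes (ester reduction).

Step 10
Reactants: 18 [(8aR)-8a-methyl-3-(propan-2-yl)-1,2,4,5,8,8a-hexahydroazulen-6-yl]methanol; 19 vanillic acid (4-hydroxy-3-methoxybenzoic acid)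
Product: 20 [(8aR)-8a-methyl-3-(propan-2-yl)-1,2,4,5,8,8a-hexahydroazulen-6-yl]methyl 4-hydroxy-3-methoxybenzoate (target)
Conditions: PPh3 (1.3 equiv), DIAD (1.3 equiv), THF, 0 → 25 °C
Reagents that add atoms: none
Why: In this Mitsunobu esterification the carboxylic acid, far more acidic than the phenol, should act as the pronucleophile and displace the primary allylic oxyphosphonium centre in an SN2 sense, so the phenol needs no protection.

Compound list
1 | diallyl adipate (diprop-2-en-1-yl hexanedioate) | C=CCOC(=O)CCCCC(=O)OCC=C | starting material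
2 | sodium enolate of prop-2-en-1-yl 2-oxocyclopentane-1-carboxylate | [Na+].C=CCOC(=O)C1=C([O-])CCC1 | intermediate (not isolated)
3 | prop-2-en-1-yl 1-methyl-2-oxocyclopentane-1-carboxylate (racemic) | C=CCOC(=O)C1(C)CCCC1=O | intermediate
4 | (2R)-2-methyl-2-(prop-2-en-1-yl)cyclopentan-1-one | C=CC[C@@]1(C)CCCC1=O | intermediate
5 | lithium (5R)-5-methyl-5-(prop-2-en-1-yl)cyclopent-1-en-1-olate | [Li+].C=CC[C@@]1(C)CCC=C1[O-] | intermediate (not isolated)
6 | (2R)-5-(2-hydroxypropan-2-yl)-2-methyl-2-(prop-2-en-1-yl)cyclopentan-1-one (C5 epimers) | C=CC[C@@]1(C)CCC(C(C)(C)O)C1=O | intermediate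
7 | (2R)-2-methyl-5-(propan-2-ylidene)-2-(prop-2-en-1-yl)cyclopentan-1-one | C=CC[C@@]1(C)CCC(=C(C)C)C1=O | intermediate
8 | lithium (5R)-5-methyl-2-(propan-2-yl)-5-(prop-2-en-1-yl)cyclopent-1-en-1-olate | [Li+].C=CC[C@@]1(C)CCC(C(C)C)=C1[O-] | intermediate (not isolated)
9 | (5R)-5-methyl-2-(propan-2-yl)-5-(prop-2-en-1-yl)cyclopent-1-en-1-yl trifluoromethanesulfonate | C=CC[C@@]1(C)CCC(C(C)C)=C1OS(=O)(=O)C(F)(F)F | intermediate
10 | (5R)-5-methyl-5-(2-oxoethyl)-2-(propan-2-yl)cyclopent-1-en-1-yl trifluoromethanesulfonate | O=CC[C@@]1(C)CCC(C(C)C)=C1OS(=O)(=O)C(F)(F)F | intermediate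
11 | diethyl prop-2-en-1-ylphosphonate | C=CCP(=O)(OCC)OCC | starting material
12 | lithium 1-(diethoxyphosphoryl)prop-2-en-1-ide | [Li+].C=C[CH-]P(=O)(OCC)OCC | intermediate (not isolated)
13 | lithium salt of ethyl 2-(diethoxyphosphoryl)but-3-enoate | [Li+].C=C[C-](C(=O)OCC)P(=O)(OCC)OCC | intermediate (not isolated)
14 | ethyl 2-(diethoxyphosphoryl)but-3-enoate (racemic) | C=CC(C(=O)OCC)P(=O)(OCC)OCC | intermediate
15 | ethyl 4-(9-borabicyclo[3.3.1]nonan-9-yl)-2-(diethoxyphosphoryl)butanoate | CCOC(=O)C(CCB1C2CCCC1CCC2)P(=O)(OCC)OCC | intermediate (not isolated)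
16 | ethyl 2-(diethoxyphosphoryl)-4-[(5R)-5-methyl-5-(2-oxoethyl)-2-(propan-2-yl)cyclopent-1-en-1-yl]butanoate (epimers at the phosphonate carbon) | CCOC(=O)C(CCC1=C(C(C)C)CC[C@]1(C)CC=O)P(=O)(OCC)OCC | intermediate (not isolated)
17 | ethyl (8aR)-8a-methyl-3-(propan-2-yl)-1,2,4,5,8,8a-hexahydroazulene-6-carboxylate | CCOC(=O)C1=CC[C@@]2(C)CCC(C(C)C)=C2CC1 | intermediate
18 | [(8aR)-8a-methyl-3-(propan-2-yl)-1,2,4,5,8,8a-hexahydroazulen-6-yl]methanol | OCC1=CC[C@@]2(C)CCC(C(C)C)=C2CC1 | intermediate
19 | vanillic acid (4-hydroxy-3-methoxybenzoic acid) | COc1cc(C(=O)O)ccc1O | starting material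
20 | [(8aR)-8a-methyl-3-(propan-2-yl)-1,2,4,5,8,8a-hexahydroazulen-6-yl]methyl 4-hydroxy-3-methoxybenzoate | COc1cc(C(=O)OCC2=CC[C@@]3(C)CCC(C(C)C)=C3CC2)ccc1O | target

Total step count: 10. Longest linear sequence: 9 steps (steps 1–6, 8, 9, 10); step 7 is a one-step side branch.

Steps most likely to fail

Step 8. The coupling and the olefination may interfere in one flask: premature intermolecular olefination with the wrong alkene geometry, oligomerisation, or loss of the aldehyde under warm aqueous base. The fallback closes the ring by olefin metathesis, sets out from 9 (with borane 15) and comes back at 17. Borane 15 is coupled with the allyl triflate 9 under the same palladium conditions, with no aldehyde present, to give ethyl 2-(diethoxyphosphoryl)-4-[(5R)-5-methyl-2-(propan-2-yl)-5-(prop-2-en-1-yl)cyclopent-1-en-1-yl]butanoate F1. Olefination of F1 with aqueous formaldehyde and K2CO3 gives the α-methylene ester ethyl 2-methylidene-4-[(5R)-5-methyl-2-(propan-2-yl)-5-(prop-2-en-1-yl)cyclopent-1-en-1-yl]butanoate F2. Ring-closing metathesis of F2 with the second-generation Grubbs catalyst (CH2Cl2, 40 °C) joins the acrylate and allyl termini, the tetrasubstituted ring alkene being inert, and gives 17.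

Step 7. Acylation may go to the γ-carbon of the allyl anion, or the vinyl group of 14 may slip into conjugation with the ester during quench and handling, which would leave no terminal alkene for hydroboration. The fallback avoids the vinyl phosphonoacetate, sets out from 11 (and 9) and comes back at 17. Phosphonate 11 is hydroborated with 9-BBN-H to diethyl [3-(9-borabicyclo[3.3.1]nonan-9-yl)propyl]phosphonate F3, which is coupled with triflate 9 (PdCl2(dppf), Cs2CO3, DMF/THF/H2O) to diethyl {3-[(5R)-5-methyl-2-(propan-2-yl)-5-(prop-2-en-1-yl)cyclopent-1-en-1-yl]propyl}phosphonate F4. Lithiation next to phosphorus, now the only acidic site (LiN(i-Pr)2, 2 equiv), and acylation with ethyl chloroformate give F1, which is carried through F2 to 17 by formaldehyde olefination and ring-closing metathesis as described for step 8.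

Step 10. The free phenol may compete as the acidic partner (aryl ether formation), or displacement may occur with allylic transposition. The fallback uses a protected acid, sets out from 18 and comes back at 20. Alcohol 18 is acylated with commercial 4-acetoxy-3-methoxybenzoic acid (EDC·HCl, DMAP, CH2Cl2) to [(8aR)-8a-methyl-3-(propan-2-yl)-1,2,4,5,8,8a-hexahydroazulen-6-yl]methyl 4-(acetyloxy)-3-methoxybenzoate F5. The aryl acetate of F5 is then removed with pyrrolidine (CH2Cl2, 0 °C), which should aminolyse the phenyl acetate much faster than the alkyl benzoate, to give 20.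

Further compounds
F1 | step 8 | ethyl 2-(diethoxyphosphoryl)-4-[(5R)-5-methyl-2-(propan-2-yl)-5-(prop-2-en-1-yl)cyclopent-1-en-1-yl]butanoate | CCOC(=O)C(CCC1=C(C(C)C)CC[C@]1(C)CC=C)P(=O)(OCC)OCC
F2 | step 8 | ethyl 2-methylidene-4-[(5R)-5-methyl-2-(propan-2-yl)-5-(prop-2-en-1-yl)cyclopent-1-en-1-yl]butanoate | CCOC(=O)C(=C)CCC1=C(C(C)C)CC[C@]1(C)CC=C
F3 | step 7 | diethyl [3-(9-borabicyclo[3.3.1]nonan-9-yl)propyl]phosphonate | CCOP(=O)(CCCB1C2CCCC1CCC2)OCC
F4 | step 7 | diethyl {3-[(5R)-5-methyl-2-(propan-2-yl)-5-(prop-2-en-1-yl)cyclopent-1-en-1-yl]propyl}phosphonate | CCOP(=O)(CCCC1=C(C(C)C)CC[C@]1(C)CC=C)OCC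
F5 | step 10 | [(8aR)-8a-methyl-3-(propan-2-yl)-1,2,4,5,8,8a-hexahydroazulen-6-yl]methyl 4-(acetyloxy)-3-methoxybenzoate | COc1cc(C(=O)OCC2=CC[C@@]3(C)CCC(C(C)C)=C3CC2)ccc1OC(C)=O
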